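I start from a small charge: G stands at 0.950 of the J charged, and in the north-west run the last reading of D is about a quarter of the J charged, well below that. So I reckon from the curve.

common to all: J 0.30 M
- north-west: G 0.285 M; temperature 50 °C; the very flask that is asked about, followed so far
- east: G 0.43 M; temperature 35 °C; run made earlier
- flask: G 0.285 M; temperature 50 °C; time 80 min

| north-west: time / min | north-west: D / % | east: time / min | east: D / % |
|---|---|---|---|
| 5.00 | 6.2 | 1.33 | 0 |
| 15.0 | 16.3 | 2.00 | 0 |
| 30.0 | 20.5 | 4.00 | 0.9 |
| 40.0 | 25.5 | 6.00 | 0.7 |
| 60.0 | 26.9 | 10.0 | 0 |
| 80.0 | 27.4 | 15.0 | 1.4 |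

(each reading ± 1 percentage point)

- blue: at 80 min take out 90% of the D then present, then wait 40 min
- violet: change nothing and wait 40 min more
- green: at 80 min raise the temperature by 15 K, then wait 40 min
- amber: at 80 min add G, 50.0% of the amount charged, then wait 40 min

- what is taken out of D is counted as made
- on the list of suspects stand: J <-> Z; G -> X; Z + X -> D; G + D -> L; Z -> Q
- additions bring no volume worth counting

- D, in percent of the J first charged, at 80 min
- what to do for the largest gain in D; "none" if nothing gains more than 2 percentage points (blue / violet / green / amber / none)
- D present, with what was taken out counted in, in percent of the J first charged, after blue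
- D present, with what was taken out counted in, in percent of the J first charged, after green

The last two north-west readings average to a plateau of 27.1%. The reading of 16.3% at 15.0 min then gives 16.4 min, my levelling time, the time in which the gap between D and its plateau falls by the factor e. At 80 min that leaves a gap of 0.2 percentage points, so I put D in the asked flask at 26.9%. The east run, colder and richer in G, shows 1.4% at 15.0 min, so I carry this levelling time to no other temperature without a new reading.

The weak link is that the levelling time hangs on one reading with a scatter of 1 point. The reading at 30.0 min gives 21.3 min instead, longer than before, with a gap of 0.64 points and D at 26.5%. I commit to that D. The gap stays below the 2 points that counts, so waiting is useless. Taking out D or heating could beat that gap if the plateau is a balance and not an end, and these readings cannot tell me which.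

The forecast gives 27.5% for D, a little above mine, with none as the best choice, 28.2% after blue and 28.3% after green: “The observed levelling is sharper, so I favour the Z → Q drain.”

    J ⇌ Z (K = 1.10, k = 8.20 × 10⁻⁴ /s, Ea = 90.0 kJ/mol, ΔH = 15.0 kJ/mol)
    G → X (k = 6.10 × 10⁻⁴ /s, Ea = 100 kJ/mol)
    Z + X → D (k = 0.0930 /M/s, Ea = 47.0 kJ/mol)
    G + D → L (k = 0.00960 /M/s, Ea = 51.0 kJ/mol)
    Z → Q (k = 7.60 × 10⁻⁴ /s, Ea = 92.0 kJ/mol)
    (constants at 50 °C)

The flask gives 26.4% at 80 min, best none, 26.9% after blue and 26.8% after green, and waiting gains 0.33 points, less than my gap. In the flask at 80.0 min, Z has a half-life of 91 min by Z + X → D, longer than the levelling time and the wait, while G, the limiting reagent, stands at 0.306% of its charge. Carried unchanged to the same flask run at 35 °C, my plateau and levelling time give D at 26.5%, but that flask stands lower, at 9.39% at 80.0 min.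

All runs are simulated from invented constants; noise was put on by code.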